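The data were generated by integration with made-up constants; the scatter is artificial.

The easy step comes first: in the midnight run the right-handed substrate still stands at 50.0 % after 60.0 min, and in the noon run at 50.4 %, so the curve to watch is the left-handed substrate.

| setting | midnight | noon | flask |
|---|---|---|---|
| left-handed substrate | 0.13 M | 0.30 M | 0.20 M |
| right-handed substrate | 0.13 M | 0.30 M | 0.20 M |
| gas | 20 mM (held) | 20 mM (held) | 20 mM (held) |
| free catalyst | 0.20 mM | 0.20 mM | 0.20 mM |
| impurity | 0.18 mM | 0.18 mM | 0.18 mM |
| remark | run made earlier | run made earlier |  |
| time |  |  | 50 min |

- midnight (time / min: left-handed substrate / %, right-handed substrate / %, left-handed product / %): 5.00: 47.0, 49.7, 3.6; 10.0: 42.5, 49.7, 7.7; 15.0: 39.0, 49.9, 10.4; 30.0: 30.8, 50.0, 20.0; 60.0: 21.7, 50.0, 28.0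
- noon (time / min: left-handed substrate / %, right-handed substrate / %, left-handed product / %): 5.00: 48.2, 49.9, 1.5; 15.0: 43.5, 49.8, 6.0; 30.0: 38.6, 49.6, 11.0; 40.0: 35.3, 49.9, 14.7; 60.0: 30.6, 50.4, 19.5

(readings scatter by 0.3 percentage points)

- free catalyst is single-handed; left-handed substrate and right-handed substrate are mirror images of each other, charged as a racemate, each of them at the stated concentration
- at the start none of the gas is in solution
- an excess is below zero if the other one leads

1. part of the left-handed substrate and right-handed substrate charged together that has reacted at 50 min
2. excess of left-handed product over right-handed product in the product at 50 min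
3. excess of right-handed substrate over left-handed substrate among what is left of the two at 50 min

Two chemists read that curve differently. The first holds to a fixed output. The left-handed product made by 5.00 min is 9.36 mM in the midnight run and 9.00 mM in the noon run, so scaling their mean to 50 min puts the flask at 22.9 % reacted.

The second objects that the midnight run read 72.8 mM at 60.0 min, less than the 112 mM a fixed output requires. She reckons pseudo-first-order instead, with a half-life that depends on loading. The last readings give 49.8 min at midnight and 84.7 min at noon, longer at the higher loading. Interpolated linearly to 0.20 M, that is 64.2 min. So she counts 0.779 half-lives for the flask, and this half-life count is the quantity to track. On her reckoning that leaves 29.1 % of left-handed substrate, which means 20.9 % reacted.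

The forecast stands on her side with a slightly higher figure: 21.3 % reacted, excesses 99 % and 27 %. Its ground: “The apparent first-order constant is lower at higher loading”.

The flask gives 21.5 %, 99.8 % and 27.3 %, a count of 0.811. Fixed output keeps the opening minutes: the flask holds 10.1 mM of left-handed product at 5.00 min, beside the two runs' figures.

    free catalyst + left-handed substrate ⇌ catalyst intermediate A (K = 75.0 L mol⁻¹, k = 18000 L mol⁻¹ min⁻¹)
    reagent + catalyst intermediate B → free catalyst + right-handed product (k = 56.0 L mol⁻¹ min⁻¹)
    free catalyst → spent catalyst B (k = 0.0300 min⁻¹)
    reagent + catalyst intermediate A → free catalyst + left-handed product (k = 2000 L mol⁻¹ min⁻¹)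
    gas ⇌ reagent, rate k5*(csat - [reagent]) (kL = 0.290 min⁻¹)
    free catalyst + impurity → spent catalyst A (k = 5400 L mol⁻¹ min⁻¹)
    free catalyst + right-handed substrate ⇌ catalyst intermediate B (K = 1.80 L mol⁻¹, k = 8500 L mol⁻¹ min⁻¹)

The excess of left-handed product owes its height to the backward run of catalyst intermediate B to free catalyst and right-handed substrate: in the run without that backward step the excess is −55.5 % instead of 99.8 %. Part of the conversion hangs on the same step: that run reaches 3.18 % reacted instead of 21.5 %. With 5.0 × 10⁻⁴ M of free catalyst in the neighbour flask, and the half-life taken as shorter in proportion to the charge, the count becomes 1.95, or 37.0 % reacted. The computed neighbour reaches 44.4 %, a count of 3.14.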